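**Retrosynthetic overview**
1. Ring B is closed last: C4–O bond by intramolecular SNAr of a tertiary alkoxide onto the 4-chloroquinolinone of the B half.
2. Ring A is closed just before: O–CH bond by Mitsunobu cyclisation with inversion, while the B half is still the electron-poor chloride.
3. Key C–C bond: Evans syn aldol joining the A-half acyl oxazolidinone to 4-chloro-3-formylquinolinone (sets C-b and C-c); the acyl carbon later becomes CMe2–O.
4. C-a: auxiliary-controlled conjugate addition of a 2-methylprop-1-enyl cuprate to an enoyl imide made by HWE olefination.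
5. Both halves come from one aldehyde (Vilsmeier reaction of 4-hydroxy-1-methylquinolin-2(1H)-one); the quinolinone rings are bought, the order of ring formation is ring A, then ring B.

Assumption and labels: the SMILES is taken as drawn. C-a is the CH bearing the 2-methylprop-1-enyl group (S), C-b the ring-fusion CH next to CMe2 (S), C-c the ring-fusion O–CH (R). Q-OTMSE = 1-methyl-2-oxo-4-[2-(trimethylsilyl)ethoxy]-1,2-dihydroquinolin-3-yl; Q-OH = its 4-hydroxy analogue; Q-Cl = 4-chloro-1-methyl-2-oxo-1,2-dihydroquinolin-3-yl; Xc = (4S)-4-benzyl-2-oxo-1,3-oxazolidin-3-yl.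

**Step 1**
Reactants: 1 4-hydroxy-1-methylquinolin-2(1H)-one
Product: 3 4-chloro-1-methyl-2-oxo-1,2-dihydroquinoline-3-carbaldehyde, via iminium chloride 2 (not isolated)
Conditions: POCl3 (3 equiv), DMF, 0 → 80 °C; then ice-water
Reagents that add atoms: POCl3 O=P(Cl)(Cl)Cl; DMF CN(C)C=O; water O
Why: Vilsmeier–Haack formylation at the nucleophilic C-3 with concurrent OH→Cl exchange of the vinylogous acid, the iminium being hydrolysed on work-up.

**Step 2**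
Reactants: 3 4-chloro-1-methyl-2-oxo-1,2-dihydroquinoline-3-carbaldehyde; 4 2-(trimethylsilyl)ethanol
Product: 5 1-methyl-2-oxo-4-[2-(trimethylsilyl)ethoxy]-1,2-dihydroquinoline-3-carbaldehyde
Conditions: NaH (1.1 equiv), THF, 0 °C → rt
Reagents that add atoms: none
Why: Addition–elimination (SNAr) at the β-chloro-enal carbon installs a fluoride-labile TMSE ether, which (unlike the chloride) will survive the cuprate step.

**Step 3**
Reactants: 6 (diethoxyphosphoryl)acetic acid; 7 (4S)-4-benzyl-1,3-oxazolidin-2-one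
Product: 9 (4S)-4-benzyl-3-[(diethoxyphosphoryl)acetyl]-1,3-oxazolidin-2-one, via pivalic mixed anhydride 8 (not isolated)
Conditions: pivaloyl chloride, Et3N, THF, −20 °C; then 7, LiCl, rt
Reagents that add atoms: none
Why: N-acylation of the oxazolidinone through a mixed pivalic anhydride under LiCl/Et3N activation gives the auxiliary-bearing HWE reagent.

**Step 4**
Reactants: 5 1-methyl-2-oxo-4-[2-(trimethylsilyl)ethoxy]-1,2-dihydroquinoline-3-carbaldehyde; 9 (4S)-4-benzyl-3-[(diethoxyphosphoryl)acetyl]-1,3-oxazolidin-2-one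
Product: 10 (4S)-4-benzyl-3-[(2E)-3-(Q-OTMSE)prop-2-enoyl]-1,3-oxazolidin-2-one
Conditions: LiCl, DIPEA, MeCN, rt
Reagents that add atoms: none
Why: Masamune–Roush Horner–Wadsworth–Emmons olefination is mild enough for the vinylogous ester and gives the E-enoyl imide.

**Step 5**
Reactants: 10 (4S)-4-benzyl-3-[(2E)-3-(Q-OTMSE)prop-2-enoyl]-1,3-oxazolidin-2-one; 11 2-methylprop-1-enylmagnesium bromide
Product: 13 (4S)-4-benzyl-3-[(3R)-5-methyl-3-(Q-OTMSE)hex-4-enoyl]-1,3-oxazolidin-2-one, via bromomagnesium Z-enolate 12 (not isolated)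
Conditions: 11 (3 equiv), CuBr·SMe2 (1.5 equiv), THF/Me2S, −78 → −20 °C
Reagents that add atoms: none
Why: Evans-auxiliary cuprate conjugate addition: the Mg-chelated syn-s-cis imide is attacked on the face opposite the benzyl group, setting C-a (3R here, S in the target).

**Step 6**
Reactants: 13 (4S)-4-benzyl-3-[(3R)-5-methyl-3-(Q-OTMSE)hex-4-enoyl]-1,3-oxazolidin-2-one; 3 4-chloro-1-methyl-2-oxo-1,2-dihydroquinoline-3-carbaldehyde
Product: 15 (4S)-4-benzyl-3-[(2S,3S)-2-[(S)-(Q-Cl)(hydroxy)methyl]-5-methyl-3-(Q-OTMSE)hex-4-enoyl]-1,3-oxazolidin-2-one, via Z-dibutylboron enolate 14 (not isolated)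
Conditions: Bu2BOTf (2 equiv), DIPEA, CH2Cl2, −78 → 0 °C; then 3, −78 → 0 °C
Reagents that add atoms: none
Why: Evans syn aldol joining the two halves: the Z-boron enolate reacts through a Zimmerman–Traxler chair on the face away from the benzyl group, setting C-b (S) and the carbinol C-c (S, inverted later).

**Step 7**
Reactants: 15 (4S)-4-benzyl-3-[(2S,3S)-2-[(S)-(Q-Cl)(hydroxy)methyl]-5-methyl-3-(Q-OTMSE)hex-4-enoyl]-1,3-oxazolidin-2-one
Product: 16 methyl (2S,3S)-2-[(S)-(Q-Cl)(hydroxy)methyl]-5-methyl-3-(Q-OTMSE)hex-4-enoate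
Conditions: MeMgBr, MeOH, CH2Cl2, 0 °C
Reagents that add atoms: methanol CO
Why: Chelation-assisted transesterification by methoxymagnesium bromide cleaves the exocyclic imide carbonyl without retro-aldol or epimerisation and returns the auxiliary.

**Step 8**
Reactants: 16 methyl (2S,3S)-2-[(S)-(Q-Cl)(hydroxy)methyl]-5-methyl-3-(Q-OTMSE)hex-4-enoate
Product: 18 4-chloro-3-[(1S,2S,3S)-1-hydroxy-2-(2-hydroxypropan-2-yl)-5-methyl-3-(Q-OTMSE)hex-4-en-1-yl]-1-methylquinolin-2(1H)-one, via methyl ketone 17 (not isolated)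
Conditions: MeMgBr (6 equiv), LaCl3·2LiCl (0.3 equiv), THF, −40 → 0 °C
Reagents that add atoms: methylmagnesium bromide C[Mg]Br
Why: Double Grignard addition to the ester gives the tertiary carbinol; the lanthanum salt suppresses enolisation and retro-aldol, and the cold magnesium alkoxide does not displace the aryl chloride.

**Step 9**
Reactants: 18 4-chloro-3-[(1S,2S,3S)-1-hydroxy-2-(2-hydroxypropan-2-yl)-5-methyl-3-(Q-OTMSE)hex-4-en-1-yl]-1-methylquinolin-2(1H)-one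
Product: 19 4-chloro-3-[(1S,2S,3S)-1-hydroxy-2-(2-hydroxypropan-2-yl)-5-methyl-3-(Q-OH)hex-4-en-1-yl]-1-methylquinolin-2(1H)-one
Conditions: TBAF, THF, 0 °C → rt; then AcOH
Reagents that add atoms: none
Why: Fluoride-triggered β-elimination of the 2-(trimethylsilyl)ethyl group frees the acidic 4-hydroxyquinolinone under non-acidic conditions.

**Step 10**
Reactants: 19 4-chloro-3-[(1S,2S,3S)-1-hydroxy-2-(2-hydroxypropan-2-yl)-5-methyl-3-(Q-OH)hex-4-en-1-yl]-1-methylquinolin-2(1H)-one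
Product: 21 (2R,3S,4S)-2-(Q-Cl)-3-(2-hydroxypropan-2-yl)-6-methyl-4-(2-methylprop-1-en-1-yl)-2,3,4,6-tetrahydro-5H-pyrano[3,2-c]quinolin-5-one, via alkoxyphosphonium betaine 20 (not isolated)
Conditions: PPh3, DIAD, THF (0.01 M), 0 °C → rt
Reagents that add atoms: none
Why: Intramolecular Mitsunobu etherification: the acidic 4-OH (pKa about 6) displaces the activated secondary carbinol by SN2 with inversion (C-c S → R), closing ring A; the tertiary alcohol is inert and the electron-poor chloro ring disfavours SN1.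

**Step 11**
Reactants: 21 (2R,3S,4S)-2-(Q-Cl)-3-(2-hydroxypropan-2-yl)-6-methyl-4-(2-methylprop-1-en-1-yl)-2,3,4,6-tetrahydro-5H-pyrano[3,2-c]quinolin-5-one
Product: 22 target CNP0210533.1
Conditions: NaH, DMF, 0 → 60 °C
Reagents that add atoms: none
Why: Intramolecular SNAr (addition–elimination) of the tertiary alkoxide at C-4 of the chloroquinolinone closes ring B; no stereocentre is touched and the cis fusion is already fixed by the cis aryl/CMe2 arrangement on ring A.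

**Compound list**
1 | 4-hydroxy-1-methylquinolin-2(1H)-one | Cn1c(=O)cc(O)c2ccccc12 | starting material
2 | 4-chloro-3-[(dimethyliminio)methyl]-1-methylquinolin-2(1H)-one chloride (not isolated) | C[N+](C)=Cc1c(Cl)c2ccccc2n(C)c1=O.[Cl-] | intermediate
3 | 4-chloro-1-methyl-2-oxo-1,2-dihydroquinoline-3-carbaldehyde | Cn1c(=O)c(C=O)c(Cl)c2ccccc12 | intermediate
4 | 2-(trimethylsilyl)ethanol | C[Si](C)(C)CCO | starting material
5 | 1-methyl-2-oxo-4-[2-(trimethylsilyl)ethoxy]-1,2-dihydroquinoline-3-carbaldehyde | Cn1c(=O)c(C=O)c(OCC[Si](C)(C)C)c2ccccc12 | intermediate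
6 | (diethoxyphosphoryl)acetic acid | CCOP(=O)(OCC)CC(=O)O | starting material
7 | (4S)-4-benzyl-1,3-oxazolidin-2-one | O=C1N[C@@H](Cc2ccccc2)CO1 | starting material
8 | (diethoxyphosphoryl)acetic pivalic anhydride (not isolated) | CCOP(=O)(OCC)CC(=O)OC(=O)C(C)(C)C | intermediate
9 | (4S)-4-benzyl-3-[(diethoxyphosphoryl)acetyl]-1,3-oxazolidin-2-one | CCOP(=O)(OCC)CC(=O)N1[C@@H](Cc2ccccc2)COC1=O | intermediate
10 | (4S)-4-benzyl-3-[(2E)-3-(Q-OTMSE)prop-2-enoyl]-1,3-oxazolidin-2-one | O=C(/C=C/c1c(OCC[Si](C)(C)C)c2ccccc2n(C)c1=O)N1[C@@H](Cc2ccccc2)COC1=O | intermediate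
11 | 2-methylprop-1-enylmagnesium bromide | CC(C)=C[Mg]Br | starting material
12 | bromomagnesium Z-enolate of 13 (not isolated) | Br[Mg]O/C(=C\[C@H](C=C(C)C)c1c(OCC[Si](C)(C)C)c2ccccc2n(C)c1=O)N1[C@@H](Cc2ccccc2)COC1=O | intermediate
13 | (4S)-4-benzyl-3-[(3R)-5-methyl-3-(Q-OTMSE)hex-4-enoyl]-1,3-oxazolidin-2-one | CC(C)=C[C@@H](CC(=O)N1[C@@H](Cc2ccccc2)COC1=O)c1c(OCC[Si](C)(C)C)c2ccccc2n(C)c1=O | intermediate
14 | Z-dibutylboron enolate of 13 (not isolated) | CCCCB(CCCC)O/C(=C\[C@H](C=C(C)C)c1c(OCC[Si](C)(C)C)c2ccccc2n(C)c1=O)N1[C@@H](Cc2ccccc2)COC1=O | intermediate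
15 | (4S)-4-benzyl-3-[(2S,3S)-2-[(S)-(Q-Cl)(hydroxy)methyl]-5-methyl-3-(Q-OTMSE)hex-4-enoyl]-1,3-oxazolidin-2-one | CC(C)=C[C@@H]([C@H](C(=O)N1[C@@H](Cc2ccccc2)COC1=O)[C@H](O)c1c(Cl)c2ccccc2n(C)c1=O)c1c(OCC[Si](C)(C)C)c2ccccc2n(C)c1=O | intermediate
16 | methyl (2S,3S)-2-[(S)-(Q-Cl)(hydroxy)methyl]-5-methyl-3-(Q-OTMSE)hex-4-enoate | CC(C)=C[C@@H]([C@H](C(=O)OC)[C@H](O)c1c(Cl)c2ccccc2n(C)c1=O)c1c(OCC[Si](C)(C)C)c2ccccc2n(C)c1=O | intermediate
17 | (3S,4S)-3-[(S)-(Q-Cl)(hydroxy)methyl]-6-methyl-4-(Q-OTMSE)hept-5-en-2-one (not isolated) | CC(C)=C[C@@H]([C@H](C(C)=O)[C@H](O)c1c(Cl)c2ccccc2n(C)c1=O)c1c(OCC[Si](C)(C)C)c2ccccc2n(C)c1=O | intermediate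
18 | 4-chloro-3-[(1S,2S,3S)-1-hydroxy-2-(2-hydroxypropan-2-yl)-5-methyl-3-(Q-OTMSE)hex-4-en-1-yl]-1-methylquinolin-2(1H)-one | CC(C)=C[C@@H]([C@H](C(C)(C)O)[C@H](O)c1c(Cl)c2ccccc2n(C)c1=O)c1c(OCC[Si](C)(C)C)c2ccccc2n(C)c1=O | intermediate
19 | 4-chloro-3-[(1S,2S,3S)-1-hydroxy-2-(2-hydroxypropan-2-yl)-5-methyl-3-(Q-OH)hex-4-en-1-yl]-1-methylquinolin-2(1H)-one | CC(C)=C[C@@H]([C@H](C(C)(C)O)[C@H](O)c1c(Cl)c2ccccc2n(C)c1=O)c1c(O)c2ccccc2n(C)c1=O | intermediate
20 | C-c O-triphenylphosphonium betaine of 19 with 4-oxido quinolinone (not isolated) | CC(C)=C[C@@H]([C@H](C(C)(C)O)[C@H](O[P+](c1ccccc1)(c1ccccc1)c1ccccc1)c1c(Cl)c2ccccc2n(C)c1=O)c1c([O-])c2ccccc2n(C)c1=O | intermediate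
21 | (2R,3S,4S)-2-(Q-Cl)-3-(2-hydroxypropan-2-yl)-6-methyl-4-(2-methylprop-1-en-1-yl)-2,3,4,6-tetrahydro-5H-pyrano[3,2-c]quinolin-5-one | CC(C)=C[C@@H]1c2c(c3ccccc3n(C)c2=O)O[C@@H](c2c(Cl)c3ccccc3n(C)c2=O)[C@H]1C(C)(C)O | intermediate
22 | CNP0210533.1, cis-fused bis(pyrano[3,2-c]quinolin-5-one) with C-a S, C-b S, C-c R | CC(C)=C[C@@H]1c2c(c3ccccc3n(C)c2=O)O[C@H]2c3c(c4ccccc4n(C)c3=O)OC(C)(C)[C@@H]12 | target

**Totals**
Total step count: 11. Longest linear sequence: 10 steps (1, 2, 4, 5, 6, 7, 8, 9, 10, 11); step 3 is a one-step side branch.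

**Three steps most likely to fail**

Step 8. The ester is hindered and carries a free β-hydroxyl, so retro-aldol, a stalled second addition or early closure of ring B can intervene. The fallback sets out from aldol adduct 15 and bypasses steps 7 to 9. AlMe3 and MeONHMe·HCl convert the imide into the Weinreb amide F1. TESOTf and 2,6-lutidine give its triethylsilyl ether F2, which can no longer undergo retro-aldol. MeMgBr then gives the silyl-protected methyl ketone F3, and MeLi with CeCl3 gives the silyl-protected tertiary alcohol F4. TBAF removes the triethylsilyl and the TMSE group together, and the route is rejoined at 19.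

Step 10. The SN2 centre is a β-branched benzylic carbinol, so elimination to the alkene or alkylation at the lactam oxygen instead of O-4 may compete. The fallback sets out from diol 18 and replaces the SN2 closure by an oxidation/reduction inversion followed by SNAr. NaH in DMF closes ring B first to give the ring-B alcohol F5. Dess–Martin periodinane gives the pyranoquinolinedione ketone F6. NaBH4 with CeCl3 delivers hydride anti to the pseudo-axial side chain and gives the cis alcohol F7, in which C-c is now R. TBAF gives the free 4-hydroxyquinolinone F8, and PhNTf2 with Et3N gives the aryl triflate F9. NaH in THF then closes ring A by SNAr with retention, and the route comes back at 22.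

Step 11. The 3-alkyl-4-chloroquinolinone is only moderately activated and the nucleophile is a tertiary alkoxide. The fallback sets out from 21 and forms the same C–O bond by palladium-catalysed intramolecular etherification (Pd(OAc)2, t-BuXPhos, Cs2CO3, toluene, 90 °C), coming back at 22; it makes no new compound (none F0).

**Further compounds**
F1 | step 8 | (2S,3S)-2-[(S)-(Q-Cl)(hydroxy)methyl]-N-methoxy-N,5-dimethyl-3-(Q-OTMSE)hex-4-enamide | CC(C)=C[C@@H]([C@H](C(=O)N(C)OC)[C@H](O)c1c(Cl)c2ccccc2n(C)c1=O)c1c(OCC[Si](C)(C)C)c2ccccc2n(C)c1=O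
F2 | step 8 | (2S,3S)-2-[(S)-(Q-Cl)(triethylsilyloxy)methyl]-N-methoxy-N,5-dimethyl-3-(Q-OTMSE)hex-4-enamide | CC(C)=C[C@@H]([C@H](C(=O)N(C)OC)[C@H](O[Si](CC)(CC)CC)c1c(Cl)c2ccccc2n(C)c1=O)c1c(OCC[Si](C)(C)C)c2ccccc2n(C)c1=O
F3 | step 8 | (3S,4S)-3-[(S)-(Q-Cl)(triethylsilyloxy)methyl]-6-methyl-4-(Q-OTMSE)hept-5-en-2-one | CC(C)=C[C@@H]([C@H](C(C)=O)[C@H](O[Si](CC)(CC)CC)c1c(Cl)c2ccccc2n(C)c1=O)c1c(OCC[Si](C)(C)C)c2ccccc2n(C)c1=O
F4 | step 8 | 4-chloro-3-[(1S,2S,3S)-2-(2-hydroxypropan-2-yl)-5-methyl-3-(Q-OTMSE)-1-(triethylsilyloxy)hex-4-en-1-yl]-1-methylquinolin-2(1H)-one | CC(C)=C[C@@H]([C@H](C(C)(C)O)[C@H](O[Si](CC)(CC)CC)c1c(Cl)c2ccccc2n(C)c1=O)c1c(OCC[Si](C)(C)C)c2ccccc2n(C)c1=O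
F5 | step 10 | (3S,4S)-4-hydroxy-2,2,6-trimethyl-3-[(1S)-3-methyl-1-(Q-OTMSE)but-2-en-1-yl]-3,4-dihydro-2H-pyrano[3,2-c]quinolin-5(6H)-one | CC(C)=C[C@@H]([C@H]1[C@H](O)c2c(OC1(C)C)c1ccccc1n(C)c2=O)c1c(OCC[Si](C)(C)C)c2ccccc2n(C)c1=O
F6 | step 10 | (3R)-2,2,6-trimethyl-3-[(1S)-3-methyl-1-(Q-OTMSE)but-2-en-1-yl]-2,3-dihydro-4H-pyrano[3,2-c]quinoline-4,5(6H)-dione | CC(C)=C[C@@H]([C@H]1C(=O)c2c(OC1(C)C)c1ccccc1n(C)c2=O)c1c(OCC[Si](C)(C)C)c2ccccc2n(C)c1=O
F7 | step 10 | (3S,4R)-4-hydroxy-2,2,6-trimethyl-3-[(1S)-3-methyl-1-(Q-OTMSE)but-2-en-1-yl]-3,4-dihydro-2H-pyrano[3,2-c]quinolin-5(6H)-one | CC(C)=C[C@@H]([C@H]1[C@@H](O)c2c(OC1(C)C)c1ccccc1n(C)c2=O)c1c(OCC[Si](C)(C)C)c2ccccc2n(C)c1=O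
F8 | step 10 | (3S,4R)-4-hydroxy-2,2,6-trimethyl-3-[(1S)-3-methyl-1-(Q-OH)but-2-en-1-yl]-3,4-dihydro-2H-pyrano[3,2-c]quinolin-5(6H)-one | CC(C)=C[C@@H]([C@H]1[C@@H](O)c2c(OC1(C)C)c1ccccc1n(C)c2=O)c1c(O)c2ccccc2n(C)c1=O
F9 | step 10 | 3-{(1S)-1-[(3S,4R)-4-hydroxy-2,2,6-trimethyl-5-oxo-3,4,5,6-tetrahydro-2H-pyrano[3,2-c]quinolin-3-yl]-3-methylbut-2-en-1-yl}-1-methyl-2-oxo-1,2-dihydroquinolin-4-yl trifluoromethanesulfonate | CC(C)=C[C@@H]([C@H]1[C@@H](O)c2c(OC1(C)C)c1ccccc1n(C)c2=O)c1c(OS(=O)(=O)C(F)(F)F)c2ccccc2n(C)c1=O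
F0 | step 11 | none | none
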